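**Retrosynthetic overview**

Drimane numbering is used: ring A = C1–C5 + C10, ring B = C5–C10, C11 = benzylic CH2. The last bond is C11–aryl, made by 9-BBN hydroboration of drima-7,9(11)-diene and B-alkyl Suzuki–Miyaura coupling with the MOM-protected bromocatechol ester (this sets C9); the diene comes from 11-nordrim-7-en-9-one by methylenation.
Ring A is disconnected at C3–C4: a metal-hydride hydrogen-atom-transfer (MHAT) 6-endo radical conjugate addition turns an isopropenyl group on C5 into the C4 gem-dimethyl carbon while it bonds to the CH2 terminus of a 2-(methoxycarbonyl)allyl arm on C10; the ester is a traceless activator (hydrolysis, photodecarboxylation).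
Enabling feature: in ring A the quaternary gem-dimethyl carbon C4 is bonded directly to the ring-fusion methine C5, so C5–C4(CH3)2 is an isopropenyl group plus one hydrogen atom (a tertiary radical); ring B with its C8 methyl, C7=C8 alkene, C9 oxygen handle and C5 stereocenter is (R)-carvone.
The precursor comes from (R)-(−)-carvone by two α′-alkylations at C10 (CH3I, then methyl 2-(bromomethyl)acrylate anti to the isopropenyl group), which fix the trans C5/C10 relation that becomes the trans ring fusion.
Order of rings: the aromatic ring and ring B are bought (bromocatechol ester, carvone); ring A is the only ring made and is closed in step 3.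

Key step: step 3

Remark: methyl 3-bromo-4,5-dihydroxybenzoate is taken as a catalogue compound; if it must be made, one Fischer esterification of commercial 3-bromo-4,5-dihydroxybenzoic acid precedes step 7.

**Route**

Step 1
Reactants: 1 (R)-(−)-carvone
Product: 3 (5R,6RS)-2,6-dimethyl-5-(prop-1-en-2-yl)cyclohex-2-en-1-one (6-methylcarvone), via lithium dienolate 2 (not isolated)
Conditions: LiN(iPr)2 (LDA), THF, −78 °C; then CH3I, −78 to 0 °C
Reagents that add atoms: iodomethane, CI
Why: Kinetic α′-deprotonation of the cross-conjugated enone at C10 and SN2 methylation of the lithium dienolate is a standard enolate alkylation, and the new C10 stereocenter may form as a mixture because it is planarised again in step 2.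

Step 2
Reactants: 3 (5R,6RS)-6-methylcarvone; 4 methyl 2-(bromomethyl)prop-2-enoate
Product: 6 methyl 2-{[(1S,6S)-1,3-dimethyl-2-oxo-6-(prop-1-en-2-yl)cyclohex-3-en-1-yl]methyl}prop-2-enoate, via lithium dienolate 5 (not isolated)
Conditions: LiN(iPr)2 (LDA), THF, −78 to −20 °C; then 4, −78 °C to rt
Reagents that add atoms: none
Why: Enolate alkylation (SN2/SN2′) with the activated allylic bromide should occur on the face of the C10 enolate carbon opposite to the neighbouring C5 isopropenyl group, so the quaternary C10 is set by substrate control with the acrylate arm trans and the methyl cis to the isopropenyl group.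

Step 3
Reactants: 6 methyl 2-{[(1S,6S)-1,3-dimethyl-2-oxo-6-(prop-1-en-2-yl)cyclohex-3-en-1-yl]methyl}prop-2-enoate
Product: 7 methyl (2RS,4aS,8aS)-4,4,7,8a-tetramethyl-8-oxo-1,2,3,4,4a,5,8,8a-octahydronaphthalene-2-carboxylate
Conditions: Fe(acac)3 (30 mol %), PhSiH3, EtOH/(CH2OH)2, 0.02 M, 60 °C
Reagents that add atoms: none
Why: An iron hydride formed from Fe(acac)3 and PhSiH3 should transfer a hydrogen atom to the terminal CH2 of the isopropenyl group (Markovnikov MHAT), which makes that CH2 the second C4 methyl and leaves a nucleophilic tertiary radical at C4; this radical adds to the unsubstituted terminus (C3) of the acrylate, and the α-ester radical at C2 is reduced by divalent iron and protonated by ethanol. The closest known reaction type is the MHAT-initiated reductive olefin coupling (Giese addition of an alkene-derived tertiary radical to an acrylate), here intramolecular. Ring A is closed by a 6-endo-trig radical addition that forms the C3–C4 bond. No stereocenter of the target is created: the trans ring fusion is the trans-1,2 relation of the arms on C5 and C10 from step 2, carried over through a chair-like transition state with both arms equatorial and the C10 methyl axial, and the only new stereocenter, C2, is uncontrolled and is deleted in step 5. The step needs hydrogen-atom transfer to the electron-rich 1,1-disubstituted isopropenyl alkene in preference to the electron-poor acrylate and trisubstituted enone, and 6-endo over 5-exo closure. The first should follow from the polarity and accessibility of the isopropenyl group, the second from the acrylate, whose α-carbon is substituted and whose β-CH2 is the electrophilic site within reach, while high dilution suppresses intermolecular addition.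

Step 4
Reactants: 7 methyl (2RS,4aS,8aS)-4,4,7,8a-tetramethyl-8-oxo-1,2,3,4,4a,5,8,8a-octahydronaphthalene-2-carboxylate
Product: 8 (2RS,4aS,8aS)-4,4,7,8a-tetramethyl-8-oxo-1,2,3,4,4a,5,8,8a-octahydronaphthalene-2-carboxylic acid
Conditions: LiOH, THF/MeOH/H2O, rt; then 1 M HCl
Reagents that add atoms: lithium hydroxide, [Li+].[OH-]
Why: Saponification (addition–elimination at the acyl carbon) of the unhindered secondary methyl ester is standard, and the enone has no epimerisable centre to lose.

Step 5
Reactants: 8 (2RS,4aS,8aS)-4,4,7,8a-tetramethyl-8-oxo-1,2,3,4,4a,5,8,8a-octahydronaphthalene-2-carboxylic acid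
Product: 9 (4aS,8aS)-2,5,5,8a-tetramethyl-4a,5,6,7,8,8a-hexahydronaphthalen-1(4H)-one (11-nordrim-7-en-9-one)
Conditions: 9-mesityl-10-phenylacridinium tetrafluoroborate (5 mol %), PhSSPh (10 mol %), iPr2NEt (20 mol %), CF3CH2OH, 450 nm LED, rt
Reagents that add atoms: none
Why: Photoredox hydrodecarboxylation (single-electron oxidation of the carboxylate by the excited acridinium, loss of CO2, hydrogen-atom transfer from thiophenol to the secondary C2 radical) is a known traceless removal of a carboxyl group and erases the C2 stereocenter.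

Step 6
Reactants: 9 11-nordrim-7-en-9-one
Product: 10 (4aS,8aS)-4,4,7,8a-tetramethyl-8-methylidene-1,2,3,4,4a,5,8,8a-octahydronaphthalene (drima-7,9(11)-diene)
Conditions: Ph3PCH3Br, KOtBu, toluene, 90 °C
Reagents that add atoms: methyltriphenylphosphonium bromide, C[P+](c1ccccc1)(c1ccccc1)c1ccccc1.[Br-]
Why: Wittig methylenation with the small non-stabilised ylide under forcing conditions is the usual answer to hindered α-quaternary ketones and should convert the C9 carbonyl into the exocyclic C9=C11 alkene without touching C5 or C10.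

Step 7
Reactants: 11 methyl 3-bromo-4,5-dihydroxybenzoate
Product: 12 methyl 3-bromo-4,5-bis(methoxymethoxy)benzoate
Conditions: MOMCl, iPr2NEt, CH2Cl2, 0 °C to rt
Reagents that add atoms: chloromethyl methyl ether, COCCl
Why: Williamson-type O-alkylation of both phenols gives acetal protecting groups that should survive the basic aqueous cross-coupling and come off under mild acid.

Step 8
Reactants: 10 drima-7,9(11)-diene; 12 methyl 3-bromo-4,5-bis(methoxymethoxy)benzoate
Product: 14 methyl 3,4-bis(methoxymethoxy)-5-{[(1S,4aS,8aS)-2,5,5,8a-tetramethyl-1,4,4a,5,6,7,8,8a-octahydronaphthalen-1-yl]methyl}benzoate, via alkylborane 13 (not isolated)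
Conditions: 10, 9-BBN dimer, THF, 0 to 50 °C; then 12, Pd(dppf)Cl2 (5 mol %), K3PO4 (3 M aq), DMF, 50 °C
Reagents that add atoms: none
Why: 9-BBN should add anti-Markovnikov to the terminal C9=C11 alkene of the diene from the α face, away from the axial C10 methyl, which sets C9 (9α-H, C11 β-equatorial), and the B-alkyl Suzuki–Miyaura coupling then joins C11 to the aryl bromide without touching C9.

Step 9
Reactants: 14 methyl 3,4-bis(methoxymethoxy)-5-{[(1S,4aS,8aS)-2,5,5,8a-tetramethyl-1,4,4a,5,6,7,8,8a-octahydronaphthalen-1-yl]methyl}benzoate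
Product: 15 methyl 3,4-dihydroxy-5-{[(1S,4aS,8aS)-2,5,5,8a-tetramethyl-1,4,4a,5,6,7,8,8a-octahydronaphthalen-1-yl]methyl}benzoate (CNP0193946.2)
Conditions: HCl (1.25 M in MeOH, cat.), MeOH/THF, 0 °C to rt, degassed
Reagents that add atoms: none
Why: Acid-catalysed transacetalisation to methanol should cleave both phenolic MOM ethers under conditions dilute and cold enough to leave the methyl ester and the trisubstituted C7=C8 alkene untouched.

**Compound list**

1 | (R)-(−)-carvone, (5R)-2-methyl-5-(prop-1-en-2-yl)cyclohex-2-en-1-one | CC1=CC[C@@H](C(C)=C)CC1=O | starting material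
2 | lithium dienolate of 1, lithium (3R)-6-methyl-3-(prop-1-en-2-yl)cyclohexa-1,5-dien-1-olate | CC1=CC[C@@H](C(C)=C)C=C1[O-].[Li+] | intermediate
3 | (5R,6RS)-2,6-dimethyl-5-(prop-1-en-2-yl)cyclohex-2-en-1-one (6-methylcarvone, both C6 epimers) | CC1=CC[C@@H](C(C)=C)C(C)C1=O | intermediate
4 | methyl 2-(bromomethyl)prop-2-enoate | COC(=O)C(=C)CBr | starting material
5 | lithium dienolate of 3, lithium (3S)-2,6-dimethyl-3-(prop-1-en-2-yl)cyclohexa-1,5-dien-1-olate | CC1=CC[C@@H](C(C)=C)C(C)=C1[O-].[Li+] | intermediate
6 | methyl 2-{[(1S,6S)-1,3-dimethyl-2-oxo-6-(prop-1-en-2-yl)cyclohex-3-en-1-yl]methyl}prop-2-enoate (acrylate arm trans, methyl cis to isopropenyl) | CC1=CC[C@@H](C(C)=C)[C@](C)(CC(=C)C(=O)OC)C1=O | intermediate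
7 | methyl (2RS,4aS,8aS)-4,4,7,8a-tetramethyl-8-oxo-1,2,3,4,4a,5,8,8a-octahydronaphthalene-2-carboxylate (trans-fused) | CC1=CC[C@H]2C(C)(C)CC(C(=O)OC)C[C@]2(C)C1=O | intermediate
8 | (2RS,4aS,8aS)-4,4,7,8a-tetramethyl-8-oxo-1,2,3,4,4a,5,8,8a-octahydronaphthalene-2-carboxylic acid | CC1=CC[C@H]2C(C)(C)CC(C(=O)O)C[C@]2(C)C1=O | intermediate
9 | (4aS,8aS)-2,5,5,8a-tetramethyl-4a,5,6,7,8,8a-hexahydronaphthalen-1(4H)-one (11-nordrim-7-en-9-one) | CC1=CC[C@H]2C(C)(C)CCC[C@]2(C)C1=O | intermediate
10 | (4aS,8aS)-4,4,7,8a-tetramethyl-8-methylidene-1,2,3,4,4a,5,8,8a-octahydronaphthalene (drima-7,9(11)-diene) | C=C1C(C)=CC[C@H]2C(C)(C)CCC[C@]12C | intermediate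
11 | methyl 3-bromo-4,5-dihydroxybenzoate | COC(=O)c1cc(O)c(O)c(Br)c1 | starting material
12 | methyl 3-bromo-4,5-bis(methoxymethoxy)benzoate | COC(=O)c1cc(OCOC)c(OCOC)c(Br)c1 | intermediate
13 | B-(drim-7-en-11-yl)-9-borabicyclo[3.3.1]nonane (5α-H, 9α-H, 10β-methyl) | CC1=CC[C@H]2C(C)(C)CCC[C@]2(C)[C@H]1CB3C4CCCC3CCC4 | intermediate
14 | methyl 3,4-bis(methoxymethoxy)-5-{[(1S,4aS,8aS)-2,5,5,8a-tetramethyl-1,4,4a,5,6,7,8,8a-octahydronaphthalen-1-yl]methyl}benzoate | COC(=O)c1cc(OCOC)c(OCOC)c(C[C@H]2C(C)=CC[C@H]3C(C)(C)CCC[C@]23C)c1 | intermediate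
15 | methyl 3,4-dihydroxy-5-{[(1S,4aS,8aS)-2,5,5,8a-tetramethyl-1,4,4a,5,6,7,8,8a-octahydronaphthalen-1-yl]methyl}benzoate | COC(=O)c1cc(O)c(O)c(C[C@H]2C(C)=CC[C@H]3C(C)(C)CCC[C@]23C)c1 | target

**Step count**

Total steps: 9. Longest linear sequence: 8 (steps 1, 2, 3, 4, 5, 6, 8, 9 from carvone); step 7 is a one-step side branch.

**Three steps most likely to fail**

Step 3 (key step). What may go wrong: hydrogen-atom transfer to the acrylate or the enone competes with transfer to the isopropenyl group, or the tertiary radical is reduced before it cyclises, so that open-chain over-reduced material forms. Fallback: setting out from 6, Markovnikov addition of HBr (HBr/AcOH, 0 °C) to the isopropenyl group should give the tertiary bromide methyl 2-{[(1S,6R)-6-(2-bromopropan-2-yl)-1,3-dimethyl-2-oxocyclohex-3-en-1-yl]methyl}prop-2-enoate F1. Slow addition of Bu3SnH/AIBN (benzene, 80 °C, high dilution) should then generate the C4 radical by bromine abstraction at that carbon only and close ring A by the same 6-endo Giese addition, which comes back to the route at 7.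

Step 6. What may go wrong: the ylide acts as a base on the hindered enone (γ-deprotonation to the dienolate) and carbonyl addition is too slow, so the ketone is returned. Fallback: setting out from 9, addition of Me3SiCH2Li/CeCl3 (THF, −78 °C) should give the β-hydroxysilane (4aS,8aS)-2,5,5,8a-tetramethyl-1-[(trimethylsilyl)methyl]-1,4,4a,5,6,7,8,8a-octahydronaphthalen-1-ol F2. Peterson elimination (KH, THF, 0 °C to rt) should then come back to the route at 10.

Step 8. What may go wrong: slow transmetalation of the β-branched alkylborane to the ortho-substituted arylpalladium bromide, so that protodeboronation and reduction of the aryl bromide take over. Fallback: setting out from 10, hydroboration as in step 8 to 13 and oxidation (NaOH, H2O2) should give (−)-drimenol F3. Appel iodination (I2, PPh3, imidazole, CH2Cl2) should give 11-iododrim-7-ene F4. Zinc insertion (Zn dust, LiCl, THF, 40 °C) should give drimenylzinc iodide F5, and Negishi coupling with 12 (Pd(OAc)2, SPhos, THF, 50 °C) should come back to the route at 14.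

**Further compounds**

F1 | step 3 | methyl 2-{[(1S,6R)-6-(2-bromopropan-2-yl)-1,3-dimethyl-2-oxocyclohex-3-en-1-yl]methyl}prop-2-enoate | CC1=CC[C@@H](C(C)(C)Br)[C@](C)(CC(=C)C(=O)OC)C1=O
F2 | step 6 | (4aS,8aS)-2,5,5,8a-tetramethyl-1-[(trimethylsilyl)methyl]-1,4,4a,5,6,7,8,8a-octahydronaphthalen-1-ol (either C1 epimer) | CC1=CC[C@H]2C(C)(C)CCC[C@]2(C)C1(O)C[Si](C)(C)C
F3 | step 8 | (−)-drimenol, [(1S,4aS,8aS)-2,5,5,8a-tetramethyl-1,4,4a,5,6,7,8,8a-octahydronaphthalen-1-yl]methanol | CC1=CC[C@H]2C(C)(C)CCC[C@]2(C)[C@H]1CO
F4 | step 8 | 11-iododrim-7-ene, (1S,4aS,8aS)-1-(iodomethyl)-2,5,5,8a-tetramethyl-1,4,4a,5,6,7,8,8a-octahydronaphthalene | CC1=CC[C@H]2C(C)(C)CCC[C@]2(C)[C@H]1CI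
F5 | step 8 | drimenylzinc iodide, {[(1S,4aS,8aS)-2,5,5,8a-tetramethyl-1,4,4a,5,6,7,8,8a-octahydronaphthalen-1-yl]methyl}zinc iodide | CC1=CC[C@H]2C(C)(C)CCC[C@]2(C)[C@H]1C[Zn]I
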